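**Plan**

- Cuts: the four phenols and the ring-B acid go back to four methyl ethers and a tert-butyl ester. A removable carboxyl group is added at C3, and the pyranone is then cut at C3–C4 and at O1–C8a.
- Enabling feature: the acyl carbon C4 and the ether oxygen O1 sit on the neighbouring ring-A carbons C4a and C8a. One 2-fluorobenzoyl chloride (C=O for C4, C–F for C8a) can therefore give both bonds to a beta-keto ester whose ketone carbon becomes C2 and already bears the ring-B benzyl group.
- Forward: ring A (bought) takes up the heptyl chain by Grignard displacement of one ortho-fluorine. Ring B (bought) is ortho-methylated, esterified, carboxylated at the new methyl group and homologated to the keto ester. The pyranone is the only ring built, and it closes when the two halves are joined.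
- The two carboxyl groups are masked orthogonally (benzyl at C3, tert-butyl on ring B). The C3 carboxyl can then be removed while the electron-rich, decarboxylation-prone ring-B acid is still an ester, and one boron tribromide step frees everything.
- Stereochemistry: none to set, because the target has no stereocentre, no stereoaxis and no configurable double bond.

Key step: step 7

Remark: the target SMILES carries no stereodescriptor and the molecule is achiral, so the route delivers the only form of the compound.

**Step 1**
Reactants: 1 2,6-difluoro-4-methoxybenzoic acid; 2 heptylmagnesium bromide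
Product: 4 2-fluoro-6-heptyl-4-methoxybenzoic acid, via bromomagnesium carboxylate 3 (not isolated)
Conditions: 2 (2.3 equiv), THF, 0 °C → rt; 1 M HCl
Reagents that add atoms: none
Why: Carboxylate-directed nucleophilic aromatic substitution on an unprotected 2-fluorobenzoic acid, in which the first equivalent of 2 forms carboxylate 3, 3 binds the second equivalent and passes the heptyl group to the adjacent C–F carbon by addition–elimination, and the product, now alkylated and lacking one activating fluorine, should resist a second displacement.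

**Step 2**
Reactants: 4 2-fluoro-6-heptyl-4-methoxybenzoic acid
Product: 5 2-fluoro-6-heptyl-4-methoxybenzoyl chloride
Conditions: (COCl)2, cat. DMF, CH2Cl2, 0 °C → rt; concentrate, use crude
Reagents that add atoms: oxalyl chloride, O=C(Cl)C(=O)Cl
Why: Vilsmeier-catalysed conversion of an acid into its chloride, to which the ether, the aryl fluoride and the alkyl chain are inert.

**Step 3**
Reactants: 6 2,4,5-trimethoxybenzoic acid
Product: 8 3,4,6-trimethoxy-2-methylbenzoic acid, via dilithio species 7 (not isolated)
Conditions: s-BuLi (2.2 equiv), TMEDA (2.2 equiv), THF, −78 °C; MeI (4 equiv), −78 °C → rt; 1 M HCl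
Reagents that add atoms: iodomethane, CI; sec-butyllithium, CCC(C)[Li] (lithium of 7)
Why: Directed ortho-metalation of an unprotected benzoic acid, in which the lithium carboxylate holds s-BuLi·TMEDA next to the only free ortho position, a site also acidified by the adjacent methoxy group, so kinetic lithiation there should beat the C–H between two methoxy groups before MeI traps the aryllithium.

**Step 4**
Reactants: 8 3,4,6-trimethoxy-2-methylbenzoic acid
Product: 9 tert-butyl 3,4,6-trimethoxy-2-methylbenzoate
Conditions: Cl3CC(=NH)Ot-Bu (2.5 equiv), cat. BF3·OEt2, CH2Cl2–cyclohexane, rt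
Reagents that add atoms: tert-butyl 2,2,2-trichloroacetimidate, CC(C)(C)OC(=N)C(Cl)(Cl)Cl
Why: Acid-catalysed tert-butyl transfer from the imidate alkylates the carboxyl oxygen (SN1-type esterification), which avoids attack at a carbonyl carbon shielded by two ortho substituents.

**Step 5**
Reactants: 9 tert-butyl 3,4,6-trimethoxy-2-methylbenzoate
Product: 11 [2-(tert-butoxycarbonyl)-3,5,6-trimethoxyphenyl]acetic acid, via benzylic lithium 10 (not isolated)
Conditions: LDA (commercial solution, 1.3 equiv), THF, −78 °C; CO2 (g), −78 → 0 °C; cold 0.5 M HCl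
Reagents that add atoms: carbon dioxide, O=C=O; lithium diisopropylamide, CC(C)N([Li])C(C)C (lithium of 10)
Why: Lateral lithiation of an o-toluate followed by carboxylation, in which LDA deprotonates the methyl group ortho to the ester, the hindered tert-butyl ester shuts off self-condensation, and CO2 gives the homophthalic half-ester.

**Step 6**
Reactants: 11 [2-(tert-butoxycarbonyl)-3,5,6-trimethoxyphenyl]acetic acid; 12 monobenzyl malonate
Product: 14 tert-butyl 2-[4-(benzyloxy)-2,4-dioxobutyl]-3,4,6-trimethoxybenzoate, via acyl imidazolide 13 (not isolated)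
Conditions: CDI (1.1 equiv), THF, rt; then 12, MgCl2, Et3N, THF–MeCN, rt → 40 °C; cold 0.5 M HCl
Reagents that add atoms: 1,1'-carbonyldiimidazole, O=C(n1ccnc1)n1ccnc1 (imidazolyl group of 13)
Why: Masamune–Brooks homologation, in which imidazolide 13 C-acylates the magnesium malonate half-ester and loss of CO2 gives the beta-keto ester under near-neutral conditions that leave the tert-butyl benzoate untouched.

**Step 7**
Reactants: 14 tert-butyl 2-[4-(benzyloxy)-2,4-dioxobutyl]-3,4,6-trimethoxybenzoate; 5 2-fluoro-6-heptyl-4-methoxybenzoyl chloride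
Product: 16 benzyl 2-{[2-(tert-butoxycarbonyl)-3,5,6-trimethoxyphenyl]methyl}-5-heptyl-7-methoxy-4-oxo-4H-chromene-3-carboxylate, via tricarbonyl 15 (not isolated)
Conditions: MgCl2 (1.2 equiv), Et3N (2.5 equiv), MeCN, 0 °C; 5, 0 °C → rt; then K2CO3 (4 equiv), DMF, 90 °C, N2, one pot
Reagents that add atoms: none
Why: MgCl2/Et3N turns 14 into its six-membered magnesium chelate, whose two oxygens are tied to the metal, so aroyl chloride 5 is taken up at the central carbon (soft-enolisation C-acylation of a beta-keto ester) and C3–C4 forms in tricarbonyl 15. Carbonate then strips the metal and gives the free enolate of 15, in which the oxygen of the arylacetyl ketone adds to the fluorine-bearing carbon ortho to the aroyl carbonyl; the Meisenheimer charge runs through C4a into the C4 carbonyl, and loss of fluoride forms O1–C8a. The pyranone thus closes as a six-membered ring by intramolecular addition–elimination, formally a 6-endo-trig attack on the C8a=C4a–C4=O unit, and the ring-A methoxy group is meta to the attacked carbon and so does not push electrons into it. The closest known reaction type is acylation of beta-keto esters or malonates with 2-halobenzoyl chlorides followed by base-induced SNAr closure, the standard entry to chromone-3- and 4-quinolone-3-carboxylates. No stereocentre is created. The step needs C- over O-acylation (secured by magnesium chelation), closure through the ketone and not the ester oxygen (the ketone is the more enolised and more nucleophilic site, and only this mode gives the 4-pyranone), and no Dieckmann or isocoumarin closure onto ring B (the benzoate is a tert-butyl ester flanked by two ortho substituents).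

**Step 8**
Reactants: 16 benzyl 2-{[2-(tert-butoxycarbonyl)-3,5,6-trimethoxyphenyl]methyl}-5-heptyl-7-methoxy-4-oxo-4H-chromene-3-carboxylate
Product: 17 2-{[2-(tert-butoxycarbonyl)-3,5,6-trimethoxyphenyl]methyl}-5-heptyl-7-methoxy-4-oxo-4H-chromene-3-carboxylic acid
Conditions: H2 (1 atm), 10% Pd/C, EtOAc, rt
Reagents that add atoms: none
Why: Catalytic hydrogenolysis cleaves only the benzylic C–O bond of the C3 ester, while the tert-butyl ester, the methyl ethers and the tetrasubstituted push–pull C2=C3 bond should not react at 1 atm.

**Step 9**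
Reactants: 17 2-{[2-(tert-butoxycarbonyl)-3,5,6-trimethoxyphenyl]methyl}-5-heptyl-7-methoxy-4-oxo-4H-chromene-3-carboxylic acid
Product: 18 tert-butyl 2-[(5-heptyl-7-methoxy-4-oxo-4H-chromen-2-yl)methyl]-3,4,6-trimethoxybenzoate
Conditions: Ag2CO3 (10 mol %), AcOH (5 mol %), DMSO, 110 °C, N2
Reagents that add atoms: none
Why: Silver(I)-catalysed protodecarboxylation of a heteroaromatic-type acid next to the C4 carbonyl (loss of CO2 to a C3–Ag species, then protonolysis), and the only decarboxylation open to the molecule because the ring-B carboxyl is still an ester.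

**Step 10**
Reactants: 18 tert-butyl 2-[(5-heptyl-7-methoxy-4-oxo-4H-chromen-2-yl)methyl]-3,4,6-trimethoxybenzoate
Product: 19 2-[(5-heptyl-7-hydroxy-4-oxo-4H-chromen-2-yl)methyl]-3,4,6-trihydroxybenzoic acid (target)
Conditions: BBr3 (10 equiv), CH2Cl2, −78 °C → rt, Ar; ice-water quench, degassed EtOAc, evaporation without heating
Reagents that add atoms: none
Why: Boron tribromide ether cleavage (O-coordination, then bromide attack at methyl) removes all four methyl groups and ionises the tert-butyl ester in the same flask, the excess reagent keeps every ring oxygen complexed so the rings are poor partners for the tert-butyl cation, and the salicylate unit stays bound as a boron chelate until the cold quench, which limits protodecarboxylation.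

**Compound list**

| No. | Name | SMILES | Role |
|---|---|---|---|
| 1 | 2,6-difluoro-4-methoxybenzoic acid | COc1cc(F)c(C(=O)O)c(F)c1 | starting material |
| 2 | heptylmagnesium bromide | CCCCCCC[Mg]Br | starting material |
| 3 | bromomagnesium 2,6-difluoro-4-methoxybenzoate (not isolated) | COc1cc(F)c(C(=O)O[Mg]Br)c(F)c1 | intermediate |
| 4 | 2-fluoro-6-heptyl-4-methoxybenzoic acid | CCCCCCCc1cc(OC)cc(F)c1C(=O)O | intermediate |
| 5 | 2-fluoro-6-heptyl-4-methoxybenzoyl chloride | CCCCCCCc1cc(OC)cc(F)c1C(=O)Cl | intermediate |
| 6 | 2,4,5-trimethoxybenzoic acid | COc1cc(OC)c(C(=O)O)cc1OC | starting material |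
| 7 | lithium 2-lithio-3,4,6-trimethoxybenzoate (not isolated) | [Li]c1c(OC)c(OC)cc(OC)c1C(=O)O[Li] | intermediate |
| 8 | 3,4,6-trimethoxy-2-methylbenzoic acid | Cc1c(OC)c(OC)cc(OC)c1C(=O)O | intermediate |
| 9 | tert-butyl 3,4,6-trimethoxy-2-methylbenzoate | Cc1c(OC)c(OC)cc(OC)c1C(=O)OC(C)(C)C | intermediate |
| 10 | tert-butyl 2-(lithiomethyl)-3,4,6-trimethoxybenzoate (not isolated) | [Li]Cc1c(OC)c(OC)cc(OC)c1C(=O)OC(C)(C)C | intermediate |
| 11 | [2-(tert-butoxycarbonyl)-3,5,6-trimethoxyphenyl]acetic acid | OC(=O)Cc1c(OC)c(OC)cc(OC)c1C(=O)OC(C)(C)C | intermediate |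
| 12 | monobenzyl malonate (3-(benzyloxy)-3-oxopropanoic acid) | OC(=O)CC(=O)OCc1ccccc1 | starting material |
| 13 | tert-butyl 2-[2-(1H-imidazol-1-yl)-2-oxoethyl]-3,4,6-trimethoxybenzoate (not isolated) | O=C(Cc1c(OC)c(OC)cc(OC)c1C(=O)OC(C)(C)C)n1ccnc1 | intermediate |
| 14 | tert-butyl 2-[4-(benzyloxy)-2,4-dioxobutyl]-3,4,6-trimethoxybenzoate | O=C(CC(=O)Cc1c(OC)c(OC)cc(OC)c1C(=O)OC(C)(C)C)OCc1ccccc1 | intermediate |
| 15 | benzyl 4-[2-(tert-butoxycarbonyl)-3,5,6-trimethoxyphenyl]-2-(2-fluoro-6-heptyl-4-methoxybenzoyl)-3-oxobutanoate (not isolated; enolised, configurationally labile) | CCCCCCCc1cc(OC)cc(F)c1C(=O)C(C(=O)OCc1ccccc1)C(=O)Cc1c(OC)c(OC)cc(OC)c1C(=O)OC(C)(C)C | intermediate |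
| 16 | benzyl 2-{[2-(tert-butoxycarbonyl)-3,5,6-trimethoxyphenyl]methyl}-5-heptyl-7-methoxy-4-oxo-4H-chromene-3-carboxylate | CCCCCCCc1cc(OC)cc2oc(Cc3c(OC)c(OC)cc(OC)c3C(=O)OC(C)(C)C)c(C(=O)OCc3ccccc3)c(=O)c12 | intermediate |
| 17 | 2-{[2-(tert-butoxycarbonyl)-3,5,6-trimethoxyphenyl]methyl}-5-heptyl-7-methoxy-4-oxo-4H-chromene-3-carboxylic acid | CCCCCCCc1cc(OC)cc2oc(Cc3c(OC)c(OC)cc(OC)c3C(=O)OC(C)(C)C)c(C(=O)O)c(=O)c12 | intermediate |
| 18 | tert-butyl 2-[(5-heptyl-7-methoxy-4-oxo-4H-chromen-2-yl)methyl]-3,4,6-trimethoxybenzoate | CCCCCCCc1cc(OC)cc2oc(Cc3c(OC)c(OC)cc(OC)c3C(=O)OC(C)(C)C)cc(=O)c12 | intermediate |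
| 19 | 2-[(5-heptyl-7-hydroxy-4-oxo-4H-chromen-2-yl)methyl]-3,4,6-trihydroxybenzoic acid | CCCCCCCc1cc(O)cc2oc(Cc3c(O)c(O)cc(O)c3C(=O)O)cc(=O)c12 | target |

**Counts**

- Total step count: 10.
- Longest linear sequence: 8 steps (6 → 19, steps 3–10). The ring-A branch (steps 1–2) joins at step 7.

**Steps most likely to fail**

1. **Step 7.**
   - What may go wrong: acyl transfer from the di-ortho-substituted chloride to the central carbon of the chelate may be slow, so that O-acylation or loss of the chloride takes over. The closure may also lag, because the heptyl group twists the aroyl carbonyl out of the ring-A plane.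
   - Fallback (sets out from 5, 12 and 11, returns at 15 and through it at 16): the two acyl groups are put on the central carbon in the reverse order.
   - Chloride 5 is first joined to the small nucleophile made from 12 (MgCl2, Et3N, MeCN) to give benzyl 3-(2-fluoro-6-heptyl-4-methoxyphenyl)-3-oxopropanoate F1.
   - Acid 11 is converted under neutral conditions with 1-chloro-N,N,2-trimethylpropenylamine into tert-butyl 2-(2-chloro-2-oxoethyl)-3,4,6-trimethoxybenzoate F2.
   - The magnesium chelate of F1 is then C-acylated by the unhindered F2 (MgCl2, pyridine, CH2Cl2). This should give 15, which is isolated and closed separately with K2CO3 in DMF to 16.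

2. **Step 9.**
   - What may go wrong: loss of CO2 from the sp2 carbon C3 may stall, or the tert-butyl ester may be shed at the temperature needed.
   - Fallback (sets out from 15, returns at 18): the carboxyl group is removed before ring closure, while it is still part of a true beta-keto acid.
   - Step 7 is stopped after the magnesium stage and 15 is isolated by an acidic wash.
   - Hydrogenolysis (H2, Pd/C, EtOAc) gives 4-[2-(tert-butoxycarbonyl)-3,5,6-trimethoxyphenyl]-2-(2-fluoro-6-heptyl-4-methoxybenzoyl)-3-oxobutanoic acid F3.
   - F3 should lose CO2 at room temperature to give tert-butyl 2-[4-(2-fluoro-6-heptyl-4-methoxyphenyl)-2,4-dioxobutyl]-3,4,6-trimethoxybenzoate F4.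
   - The enolate of this 1-(2-fluoroaryl)-1,3-diketone is closed by intramolecular O-arylation (K2CO3, DMF, 100 °C) to 18.

3. **Step 10.**
   - What may go wrong: HBr may protodecarboxylate the freed 2,4-dihydroxybenzoic acid unit during reaction or quench. Air oxidation of the 1,2,4-trihydroxyarene is a second hazard.
   - Fallback (sets out from 18, returns at 19): the carboxyl group is given up on purpose and put back last.
   - After the boron tribromide treatment the crude material is warmed in dilute aqueous acid until loss of CO2 is complete. This should give 5-heptyl-7-hydroxy-2-[(2,3,5-trihydroxyphenyl)methyl]-4H-chromen-4-one F5.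
   - Heating F5 with methyl magnesium carbonate in DMF (about 120 °C, argon), followed by a cold acidic quench, should carboxylate ring B at the position flanked by the benzylic carbon. That position is ortho to one hydroxyl and para to another, and it is the site taken in the same chelation-driven carboxylation of 5-alkylresorcinols.
   - The ring-A phenol is a vinylogous acid tied to the C4 carbonyl and should stay out.

**Further compounds**

F1 | step 7 | benzyl 3-(2-fluoro-6-heptyl-4-methoxyphenyl)-3-oxopropanoate | CCCCCCCc1cc(OC)cc(F)c1C(=O)CC(=O)OCc1ccccc1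
F2 | step 7 | tert-butyl 2-(2-chloro-2-oxoethyl)-3,4,6-trimethoxybenzoate | O=C(Cl)Cc1c(OC)c(OC)cc(OC)c1C(=O)OC(C)(C)C
F3 | step 9 | 4-[2-(tert-butoxycarbonyl)-3,5,6-trimethoxyphenyl]-2-(2-fluoro-6-heptyl-4-methoxybenzoyl)-3-oxobutanoic acid | CCCCCCCc1cc(OC)cc(F)c1C(=O)C(C(=O)O)C(=O)Cc1c(OC)c(OC)cc(OC)c1C(=O)OC(C)(C)C
F4 | step 9 | tert-butyl 2-[4-(2-fluoro-6-heptyl-4-methoxyphenyl)-2,4-dioxobutyl]-3,4,6-trimethoxybenzoate | CCCCCCCc1cc(OC)cc(F)c1C(=O)CC(=O)Cc1c(OC)c(OC)cc(OC)c1C(=O)OC(C)(C)C
F5 | step 10 | 5-heptyl-7-hydroxy-2-[(2,3,5-trihydroxyphenyl)methyl]-4H-chromen-4-one | CCCCCCCc1cc(O)cc2oc(Cc3cc(O)cc(O)c3O)cc(=O)c12
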